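The data stem from a simulated flask for an exercise; scatter was added.

Watch the reagent.

| flask | starting material | second substrate | reagent | free catalyst | remark | time |
|---|---|---|---|---|---|---|
| spring | 10 mM | 28 mM | 20 mM | 0.20 mM | run made earlier |  |
| winter | 10 mM | 44 mM | 20 mM | 0.20 mM | run made earlier |  |
| noon | 5 mM | 20 mM | 20 mM | 0.20 mM | run made earlier |  |
| flask | 10 mM | 20.0 mM | 20.0 mM | 0.20 mM |  | 4.0 h |

| run | time / h | target / % | uncatalysed product / % | starting material / % |
|---|---|---|---|---|
| spring | 0.667 | 48.9 | 41.2 | 9.6 |
| spring | 1.50 | 49.1 | 41.3 | 9.7 |
| spring | 3.00 | 48.9 | 41.7 | 9.4 |
| spring | 5.00 | 47.7 | 41.5 | 9.4 |
| winter | 1.33 | 35.6 | 46.9 | 16.7 |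
| winter | 2.50 | 36.3 | 45.9 | 18.6 |
| winter | 4.00 | 35.4 | 46.2 | 17.5 |
| winter | 5.00 | 35.9 | 46.0 | 17.1 |
| noon | 0.417 | 59.9 | 39.3 | 0 |
| noon | 0.833 | 59.8 | 40.5 | 0 |
| noon | 2.00 | 60.2 | 39.0 | 0 |
| noon | 5.00 | 59.2 | 40.0 | 0 |

(readings scatter by 0.5 percentage points)

- what was read earlier has a scatter of 0.5 percentage points, one standard deviation
- steps thought possible: starting material + free catalyst <-> catalyst intermediate A; reagent + catalyst intermediate A -> free catalyst + target; second substrate + free catalyst <-> catalyst intermediate B; reagent + catalyst intermediate B -> free catalyst + second product; starting material + reagent -> uncatalysed product
- the reaction counts as stopped when no species that holds the starting material changes by six tenths of a point or more over the second half of the time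

1. the state of affairs at 4.0 h: stopped, and by what, or still going (forward and back rates have come level / no working catalyst is left / all of the starting material has reacted / it is still moving / the reagent has run out first)
2. the target standing at 4.0 h, as a percentage of the starting material charged
3. the uncatalysed product standing at 4.0 h, as a percentage of the starting material charged

In the first instants of the flask, free catalyst can bind starting material or second substrate, but you cannot read this stage, because the noon run already stands at 59.9% of target at 0.417 h and at 59.2% at 5.00 h, so its course is over well before the 4.0 h asked of the flask.

Through the middle of the flask, reagent is spent through catalyst intermediate A on target, through catalyst intermediate B on second product, and directly on starting material to give uncatalysed product. Target and uncatalysed product each take one starting material, so if target forms at the pace at which free catalyst takes up starting material, starting material cancels from the ratio of the two rates, which then goes with free catalyst over reagent. Hence the quantity to carry is the split, a selectivity factor: target formed per uncatalysed product formed, read as 1.51 from the noon run. At fixed second substrate and reagent charges it should follow the catalyst charged. With more second substrate the last readings give less, 1.15 in the spring run and 0.780 in the winter run. The flask has the noon run's second substrate, reagent and catalyst charges, so I take the noon split for it, which sends 60.1% of the reacted starting material to target.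

At the end of the flask, starting material and second substrate together exceed the reagent charge, which makes reagent the limiting reagent, and I expect a stop with some starting material standing, as in the spring run with 9.4%. The forecast says the reagent has run out first, with target 56.8% and uncatalysed product 38.7%, a split of 1.47, slightly below mine: “The plateaus with starting material left (spring, winter) look like reagent exhaustion.”

The flask gives the reagent has run out first, with 0% of the reagent left at 4.00 h, target 59.1% and uncatalysed product 36.9%, a split of 1.60.

    starting material + free catalyst ⇌ catalyst intermediate A (K = 9200 /M, k = 220 /M/s)
    reagent + catalyst intermediate A → free catalyst + target (k = 400 /M/s)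
    second substrate + free catalyst ⇌ catalyst intermediate B (K = 910 /M, k = 230 /M/s)
    reagent + catalyst intermediate B → free catalyst + second product (k = 34.0 /M/s)
    starting material + reagent → uncatalysed product (k = 0.430 /M/s)

Now take the neighbouring flask with 0.34 mM of free catalyst, the other charges held. The catalyst ratio of 1.70 turns the flask's split into 2.72. That neighbour stands at target 69.1% and uncatalysed product 24.8%, a split of 2.79, with 4.97% of its starting material left.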